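- How much E stands in the flask at 6.0 h, and how near saturation is L then?

all flasks: Z 24 mM (held)

| charge | Q | remark | time |
|---|---|---|---|
| north-east | 0.048 M | run made earlier |  |
| south-east | 0.19 M | run made earlier |  |
| flask | 0.096 M |  | 6.0 h |

| north-east: time / h | north-east: E / % | south-east: time / h | south-east: E / % |
|---|---|---|---|
| 0.417 | 0 | 0.417 | 0.2 |
| 0.667 | 1.4 | 0.667 | 0.8 |
| 1.33 | 2.0 | 1.33 | 2.1 |
| 2.50 | 4.8 | 2.50 | 4.0 |
| 5.00 | 9.4 | 5.00 | 6.2 |

(readings scatter by 0.3 percentage points)

1. E at 6.0 h, in percent of the Q charged
2. concentration of L in solution at 6.0 h, in percent of saturation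

- the numbers in the tables scatter with a standard deviation of 0.3 percentage points
- at the start none of Z is in solution
- L is what Z becomes in solution

- First instants: no L is in solution at the start. The north-east run's late slope, 0.0202 h⁻¹ of the charge, carried back to zero E gives a delay of 0.338 h, which I read as the solution filling with L.
- Middle: I let the slope depend on E as a concentration, not as a percentage. The north-east run gives its slope at a mean E of 2.74 mM, and the south-east run's last stretch gives 0.00880 h⁻¹ at 9.69 mM.
- A straight line through these two reaches zero slope at 15.1 mM and starts at 0.0246 h⁻¹. I call that level the ceiling of E, the E at which this line gives no further rise, a reading from scattered slopes. The south-east stretch left out of the line reads 0.0175 h⁻¹ at 4.56 mM, where the line says 0.0172 h⁻¹.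
- End: up to 6.0 h I let the flask climb towards the ceiling with a time constant, ceiling over charge times starting slope, of 6.37 h. My reckoning gives E at 9.24%. The flask's L is used at 2.36 mM h⁻¹, much less than the 71.0 mM h⁻¹ that could enter an empty solution, so I put L at 96.7%.
- The forecast says 9.3% and 96%, and of the south-east slowing it says: “This suggests product inhibition or catalyst loss, though the cause is unclear”.

    L ⇌ X (K = 3.50, k = 2.00 × 10⁻⁶ s⁻¹)
    L + E → G (k = 4.90 × 10⁻⁴ M⁻¹ s⁻¹)
    Q + E → J (k = 2.60 × 10⁻⁴ M⁻¹ s⁻¹)
    Z ⇌ L, rate k4*(csat - [L]) (kL = 4.70 × 10⁻⁴ s⁻¹)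
    Q + L → E (k = 3.20 × 10⁻⁴ M⁻¹ s⁻¹)

- The flask gives 9.44% and 93.5%, so its E is 9.06 mM, below the ceiling. Beside E it holds J at 4.81%, each J counting double in that percentage, and G at 1.16%. On the neighbouring flask, with 0.024 M of Q, I keep the ceiling; the time constant becomes 25.5 h, and I reckon 12.5% of its charge. That flask gives 11.5%.

The earlier runs and the new flask stem from a simulated flask with constants of no real substance; the scatter is artificial.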